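**Plan**

1. Retrosynthesis: global hydrogenolysis last; then cut the interflavan bond C4(upper)–C6(lower); then the two galloyl esters at O3 and O3' of the lower unit; then, in the lower flavan, C3–C4 (aldol) and O1–C2 (oxa-Michael), back to a ring A salicylaldehyde and a ring B cinnamaldehyde.
2. Enabling feature: in ring A of the lower unit O1 (on C8a) and C4 (on C4a) sit on adjacent carbons, and C3 carries oxygen. Ring C therefore maps onto a 2-hydroxybenzaldehyde (phenol O = O1, formyl C = C4) plus an enal (β-carbon = C2, α-carbon = C3). The enal formyl carbon is a temporary activating group, later exchanged for the C3 oxygen by Baeyer–Villiger oxidation.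
3. Forward order: ring A aldehyde and ring B enal are made separately; one domino operation forms O1–C2 and then closes ring C through C3–C4; formyl-to-oxygen exchange gives the C3 ketone; cis reduction; C8 bromination, desilylation and double galloylation; interflavan coupling; hydrogenolysis.
4. Stereochemistry: lower C2 from the prolinol silyl ether catalyst; lower C3 from hydride attack anti to the C2 aryl group; upper C2 and C3 from (−)-epicatechin; upper C4 from attack of the lower unit anti to the C3 hydroxyl and C2 aryl groups (3,4-trans, 4β).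
5. Regiochemistry: 4→6 (not 4→8) by a bromine that blocks C8 of the lower unit; O3' versus O4'/O5' of ring B by a diphenylmethylene ketal plus a silyl ether.

Key step: step 5

Assumption: the (S)-configured catalyst is taken to deliver the phenoxide to the enal β-carbon face that gives the (2R) series, as the usual shielding model predicts. Unprimed locants and ring letters A, B, C refer to the lower (epigallocatechin) unit; "upper" marks the epicatechin unit.

**Route**

Step 1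
Reactants: 1 2,4,6-trihydroxybenzaldehyde
Product: 2 2,4-bis(benzyloxy)-6-hydroxybenzaldehyde
Conditions: BnBr (2.1 equiv), K2CO3, DMF, 0 °C to rt
Reagents that add atoms: benzyl bromide, BrCc1ccccc1
Why: Williamson etherification should alkylate the para phenol and one of the two equivalent ortho phenols, while the remaining ortho phenol is held back by its hydrogen bond to the formyl oxygen.

Step 2
Reactants: 3 3,4,5-trihydroxybenzaldehyde
Product: 4 7-hydroxy-2,2-diphenyl-1,3-benzodioxole-5-carbaldehyde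
Conditions: Ph2CCl2, K2CO3, MeCN, rt to 50 °C
Reagents that add atoms: dichlorodiphenylmethane, ClC(Cl)(c1ccccc1)c1ccccc1
Why: Catechol ketalisation with dichlorodiphenylmethane should bridge the 4-oxygen and one neighbouring oxygen (the two choices are equivalent), leaving a single meta phenol free.

Step 3
Reactants: 4 7-hydroxy-2,2-diphenyl-1,3-benzodioxole-5-carbaldehyde
Product: 5 2,2-diphenyl-7-(triisopropylsilyloxy)-1,3-benzodioxole-5-carbaldehyde
Conditions: i-Pr3SiCl, imidazole, DMF, rt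
Reagents that add atoms: chlorotriisopropylsilane, CC(C)[Si](Cl)(C(C)C)C(C)C
Why: Silylation of the one free phenol gives an aryl silyl ether that is orthogonal to benzyl ethers and to the ketal and marks the future O3'.

Step 4
Reactants: 5 2,2-diphenyl-7-(triisopropylsilyloxy)-1,3-benzodioxole-5-carbaldehyde
Product: 6 (E)-3-[2,2-diphenyl-7-(triisopropylsilyloxy)-1,3-benzodioxol-5-yl]prop-2-enal
Conditions: Ph3P=CHCHO (1.1 equiv), toluene, 80 °C
Reagents that add atoms: (triphenylphosphoranylidene)acetaldehyde, O=CC=P(c1ccccc1)(c1ccccc1)c1ccccc1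
Why: Wittig olefination with the stabilised formylmethylene ylide should give the (E)-cinnamaldehyde by two-carbon homologation.

Step 5
Reactants: 2 2,4-bis(benzyloxy)-6-hydroxybenzaldehyde, 6 (E)-3-[2,2-diphenyl-7-(triisopropylsilyloxy)-1,3-benzodioxol-5-yl]prop-2-enal
Product: 9 (R)-5,7-bis(benzyloxy)-2-[2,2-diphenyl-7-(triisopropylsilyloxy)-1,3-benzodioxol-5-yl]-2H-chromene-3-carbaldehyde, via oxa-Michael enamine 7 (not isolated), via aldol iminium zwitterion 8 (not isolated)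
Conditions: (S)-α,α-diphenylprolinol trimethylsilyl ether (20 mol %), 2-nitrobenzoic acid (20 mol %), 4 Å molecular sieves, toluene, rt to 40 °C
Reagents that add atoms: none
Why: The amine condenses with enal 6 to an (E)-iminium ion, the phenoxide of 2 adds to its β-carbon on the face remote from the CPh2(OSiMe3) group to give enamine 7, the enamine α-carbon (future C3) then attacks the neighbouring formyl carbon (future C4) to form the C3–C4 bond and close ring C, and zwitterion 8 loses water and the catalyst to give the conjugated aldehyde 9. The closest known reaction type is the diarylprolinol silyl ether catalysed domino oxa-Michael/aldol condensation of salicylaldehydes with cinnamaldehydes to 2-aryl-2H-chromene-3-carbaldehydes. Ring C, the only ring formed, closes in a 6-(enolexo)-exo-trig aldol addition. The one stereocenter that survives, C2, is set in the oxa-Michael event by the catalyst, and the centres formed transiently at C3 and C4 are erased by the dehydration. The step needs enantioface selectivity, which the shielding group of the catalyst supplies, and it needs the reversible oxa-Michael adduct to be trapped before it reverts or racemises, which the intramolecular aldol onto the ortho formyl group and the irreversible dehydration provide. Chemoselectivity follows from 2 having a single free phenol placed ortho to its only aldehyde and from the silyl and ketal protection of all ring B oxygens of 6.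

Step 6
Reactants: 9 (R)-5,7-bis(benzyloxy)-2-[2,2-diphenyl-7-(triisopropylsilyloxy)-1,3-benzodioxol-5-yl]-2H-chromene-3-carbaldehyde
Product: 11 (R)-5,7-bis(benzyloxy)-2-[2,2-diphenyl-7-(triisopropylsilyloxy)-1,3-benzodioxol-5-yl]chroman-3-one, via enol formate 10 (not isolated)
Conditions: mCPBA (1.05 equiv), CH2Cl2, 0 °C; then KHCO3 (cat.), MeOH/THF, 0 °C
Reagents that add atoms: 3-chloroperoxybenzoic acid, OOC(=O)c1cccc(Cl)c1
Why: Baeyer–Villiger oxidation of the α,β-unsaturated aldehyde should proceed with migration of the electron-rich alkenyl group to give the enol formate, whose mild methanolysis unmasks the C3 ketone with C4 now a methylene group and C2 untouched.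

Step 7
Reactants: 11 (R)-5,7-bis(benzyloxy)-2-[2,2-diphenyl-7-(triisopropylsilyloxy)-1,3-benzodioxol-5-yl]chroman-3-one
Product: 12 (2R,3R)-5,7-bis(benzyloxy)-2-[2,2-diphenyl-7-(triisopropylsilyloxy)-1,3-benzodioxol-5-yl]chroman-3-ol
Conditions: LiBH(s-Bu)3, LiBr, THF, −78 °C; then H2O
Reagents that add atoms: none
Why: The bulky hydride should attack the C3 ketone anti to the C2 aryl group and give the 2,3-cis alcohol, the standard flavan-3-one reduction to the epi series.

Step 8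
Reactants: 12 (2R,3R)-5,7-bis(benzyloxy)-2-[2,2-diphenyl-7-(triisopropylsilyloxy)-1,3-benzodioxol-5-yl]chroman-3-ol
Product: 13 (2R,3R)-5,7-bis(benzyloxy)-8-bromo-2-[2,2-diphenyl-7-(triisopropylsilyloxy)-1,3-benzodioxol-5-yl]chroman-3-ol
Conditions: NBS (1.0 equiv), CH2Cl2, −78 °C to 0 °C
Reagents that add atoms: N-bromosuccinimide, O=C1CCC(=O)N1Br
Why: Electrophilic bromination of 5,7-dialkoxyflavans should occur at C8 of the phloroglucinol-type ring A, which is far more reactive than ring B, and leaves C6 as the only nucleophilic carbon.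

Step 9
Reactants: 13 (2R,3R)-5,7-bis(benzyloxy)-8-bromo-2-[2,2-diphenyl-7-(triisopropylsilyloxy)-1,3-benzodioxol-5-yl]chroman-3-ol
Product: 14 (2R,3R)-5,7-bis(benzyloxy)-8-bromo-2-(7-hydroxy-2,2-diphenyl-1,3-benzodioxol-5-yl)chroman-3-ol
Conditions: Bu4NF, AcOH, THF, 0 °C
Reagents that add atoms: none
Why: Buffered fluoride cleaves the aryl silyl ether and frees the 3'-phenol without touching benzyl ethers, ketal or aryl bromide.

Step 10
Reactants: 14 (2R,3R)-5,7-bis(benzyloxy)-8-bromo-2-(7-hydroxy-2,2-diphenyl-1,3-benzodioxol-5-yl)chroman-3-ol, 15 3,4,5-tris(benzyloxy)benzoic acid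
Product: 16 (2R,3R)-5,7-bis(benzyloxy)-8-bromo-2-{2,2-diphenyl-7-[3,4,5-tris(benzyloxy)benzoyloxy]-1,3-benzodioxol-5-yl}chroman-3-yl 3,4,5-tris(benzyloxy)benzoate
Conditions: 15 (3 equiv), EDC·HCl, DMAP, CH2Cl2, rt
Reagents that add atoms: none
Why: Steglich esterification should acylate the only two free hydroxyls, the C3 alcohol and the 3'-phenol, in one operation with no change at any stereocenter.

Step 11
Reactants: 17 (−)-epicatechin
Product: 18 5,7,3',4'-tetra-O-benzyl-(−)-epicatechin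
Conditions: BnBr (4.2 equiv), K2CO3, DMF, 0 °C to rt
Reagents that add atoms: benzyl bromide, BrCc1ccccc1
Why: Williamson etherification under carbonate base alkylates the four phenols and leaves the less acidic C3 alcohol free.

Step 12
Reactants: 18 5,7,3',4'-tetra-O-benzyl-(−)-epicatechin
Product: 19 5,7,3',4'-tetra-O-benzyl-8-bromo-(−)-epicatechin
Conditions: NBS (1.0 equiv), CH2Cl2, −78 °C to rt
Reagents that add atoms: N-bromosuccinimide, O=C1CCC(=O)N1Br
Why: Electrophilic bromination at C8 of the upper ring A removes the most nucleophilic carbon of the future electrophile and so curbs its self-condensation.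

Step 13
Reactants: 19 5,7,3',4'-tetra-O-benzyl-8-bromo-(−)-epicatechin
Product: 20 (2R,3R,4S)-5,7-bis(benzyloxy)-2-[3,4-bis(benzyloxy)phenyl]-8-bromo-4-(2-hydroxyethoxy)chroman-3-ol
Conditions: DDQ, ethylene glycol, CH2Cl2, rt
Reagents that add atoms: ethylene glycol, OCCO
Why: DDQ abstracts the benzylic C4 hydride, and the glycol traps the resulting ring A stabilised cation anti to the C3 hydroxyl, giving the 4β ether as an ionisable handle.

Step 14
Reactants: 16 (2R,3R)-5,7-bis(benzyloxy)-8-bromo-2-{2,2-diphenyl-7-[3,4,5-tris(benzyloxy)benzoyloxy]-1,3-benzodioxol-5-yl}chroman-3-yl 3,4,5-tris(benzyloxy)benzoate, 20 (2R,3R,4S)-5,7-bis(benzyloxy)-2-[3,4-bis(benzyloxy)phenyl]-8-bromo-4-(2-hydroxyethoxy)chroman-3-ol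
Product: 21 5,7,3',4'-tetra-O-benzyl-8-bromoepicatechin-(4β→6)-[5,7-di-O-benzyl-8-bromo-4',5'-O-diphenylmethylene-epigallocatechin 3,3'-bis(3,4,5-tri-O-benzylgallate)]
Conditions: 16 (3 equiv, surplus recovered), Me3SiOTf (0.3 equiv), CH2Cl2, −78 °C to −40 °C; Et3N quench
Reagents that add atoms: none
Why: Lewis acid ionisation of the C4 ether gives a benzylic cation that should undergo Friedel–Crafts attack by C6 of 16, its only free activated carbon, from the face anti to the C3 hydroxyl and C2 aryl groups, so that the 4β (3,4-trans) 4→6 bond results.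

Step 15
Reactants: 21 5,7,3',4'-tetra-O-benzyl-8-bromoepicatechin-(4β→6)-[5,7-di-O-benzyl-8-bromo-4',5'-O-diphenylmethylene-epigallocatechin 3,3'-bis(3,4,5-tri-O-benzylgallate)]
Product: 22 epicatechin-(4β→6)-epigallocatechin 3,3'-di-O-gallate (CNP0237700.1)
Conditions: H2 (1 atm), Pd(OH)2/C, NaOAc (2.2 equiv), THF/MeOH/H2O, rt
Reagents that add atoms: none
Why: Hydrogenolysis should cleave the twelve benzyl ethers, the diphenylmethylene ketal and both aryl C–Br bonds while the esters and the interflavan bond persist, the acetate buffer taking up HBr without becoming basic enough to move the 3'-ester to O4'.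

**Compound list**

1 | 2,4,6-trihydroxybenzaldehyde | O=Cc1c(O)cc(O)cc1O | starting material
2 | 2,4-bis(benzyloxy)-6-hydroxybenzaldehyde | O=Cc1c(O)cc(OCc2ccccc2)cc1OCc1ccccc1 | intermediate
3 | 3,4,5-trihydroxybenzaldehyde | O=Cc1cc(O)c(O)c(O)c1 | starting material
4 | 7-hydroxy-2,2-diphenyl-1,3-benzodioxole-5-carbaldehyde | O=Cc1cc(O)c2OC(c3ccccc3)(c3ccccc3)Oc2c1 | intermediate
5 | 2,2-diphenyl-7-(triisopropylsilyloxy)-1,3-benzodioxole-5-carbaldehyde | O=Cc1cc(O[Si](C(C)C)(C(C)C)C(C)C)c2OC(c3ccccc3)(c3ccccc3)Oc2c1 | intermediate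
6 | (E)-3-[2,2-diphenyl-7-(triisopropylsilyloxy)-1,3-benzodioxol-5-yl]prop-2-enal | O=C/C=C/c1cc(O[Si](C(C)C)(C(C)C)C(C)C)c2OC(c3ccccc3)(c3ccccc3)Oc2c1 | intermediate
7 | oxa-Michael enamine: aryl ether of 2 at the β-carbon of 6, held as the (E)-enamine of the (S)-catalyst; ether carbon (S) by CIP, same spatial arrangement as C2 of 9 | O=Cc1c(OCc2ccccc2)cc(OCc2ccccc2)cc1O[C@@H](/C=C/N1CCC[C@H]1C(O[Si](C)(C)C)(c1ccccc1)c1ccccc1)c1cc(O[Si](C(C)C)(C(C)C)C(C)C)c2OC(c3ccccc3)(c3ccccc3)Oc2c1 | intermediate (not isolated)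
8 | aldol iminium zwitterion: ring-closed 4-oxido-chroman bearing the catalyst iminium at C3; C2 as in 9, C3 and C4 transient and unspecified | [O-]C1c2c(OCc3ccccc3)cc(OCc3ccccc3)cc2O[C@H](c2cc(O[Si](C(C)C)(C(C)C)C(C)C)c3OC(c4ccccc4)(c4ccccc4)Oc3c2)C1C=[N+]1CCC[C@H]1C(O[Si](C)(C)C)(c1ccccc1)c1ccccc1 | intermediate (not isolated)
9 | (R)-5,7-bis(benzyloxy)-2-[2,2-diphenyl-7-(triisopropylsilyloxy)-1,3-benzodioxol-5-yl]-2H-chromene-3-carbaldehyde | CC(C)[Si](Oc1cc([C@H]2Oc3cc(OCc4ccccc4)cc(OCc4ccccc4)c3C=C2C=O)cc2OC(c3ccccc3)(c3ccccc3)Oc12)(C(C)C)C(C)C | intermediate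
10 | (R)-5,7-bis(benzyloxy)-2-[2,2-diphenyl-7-(triisopropylsilyloxy)-1,3-benzodioxol-5-yl]-2H-chromen-3-yl formate | CC(C)[Si](Oc1cc([C@H]2Oc3cc(OCc4ccccc4)cc(OCc4ccccc4)c3C=C2OC=O)cc2OC(c3ccccc3)(c3ccccc3)Oc12)(C(C)C)C(C)C | intermediate (not isolated)
11 | (R)-5,7-bis(benzyloxy)-2-[2,2-diphenyl-7-(triisopropylsilyloxy)-1,3-benzodioxol-5-yl]chroman-3-one | CC(C)[Si](Oc1cc([C@H]2Oc3cc(OCc4ccccc4)cc(OCc4ccccc4)c3CC2=O)cc2OC(c3ccccc3)(c3ccccc3)Oc12)(C(C)C)C(C)C | intermediate
12 | (2R,3R)-5,7-bis(benzyloxy)-2-[2,2-diphenyl-7-(triisopropylsilyloxy)-1,3-benzodioxol-5-yl]chroman-3-ol | CC(C)[Si](Oc1cc([C@H]2Oc3cc(OCc4ccccc4)cc(OCc4ccccc4)c3C[C@H]2O)cc2OC(c3ccccc3)(c3ccccc3)Oc12)(C(C)C)C(C)C | intermediate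
13 | (2R,3R)-5,7-bis(benzyloxy)-8-bromo-2-[2,2-diphenyl-7-(triisopropylsilyloxy)-1,3-benzodioxol-5-yl]chroman-3-ol | CC(C)[Si](Oc1cc([C@H]2Oc3c(Br)c(OCc4ccccc4)cc(OCc4ccccc4)c3C[C@H]2O)cc2OC(c3ccccc3)(c3ccccc3)Oc12)(C(C)C)C(C)C | intermediate
14 | (2R,3R)-5,7-bis(benzyloxy)-8-bromo-2-(7-hydroxy-2,2-diphenyl-1,3-benzodioxol-5-yl)chroman-3-ol | Oc1cc([C@H]2Oc3c(Br)c(OCc4ccccc4)cc(OCc4ccccc4)c3C[C@H]2O)cc2OC(c3ccccc3)(c3ccccc3)Oc12 | intermediate
15 | 3,4,5-tris(benzyloxy)benzoic acid | OC(=O)c1cc(OCc2ccccc2)c(OCc2ccccc2)c(OCc2ccccc2)c1 | starting material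
16 | (2R,3R)-5,7-bis(benzyloxy)-8-bromo-2-{2,2-diphenyl-7-[3,4,5-tris(benzyloxy)benzoyloxy]-1,3-benzodioxol-5-yl}chroman-3-yl 3,4,5-tris(benzyloxy)benzoate | O=C(Oc1cc([C@H]2Oc3c(Br)c(OCc4ccccc4)cc(OCc4ccccc4)c3C[C@H]2OC(=O)c2cc(OCc3ccccc3)c(OCc3ccccc3)c(OCc3ccccc3)c2)cc2OC(c3ccccc3)(c3ccccc3)Oc12)c1cc(OCc2ccccc2)c(OCc2ccccc2)c(OCc2ccccc2)c1 | intermediate
17 | (−)-epicatechin, (2R,3R) | C1c2c(O)cc(O)cc2O[C@H](c2ccc(O)c(O)c2)[C@@H]1O | starting material
18 | 5,7,3',4'-tetra-O-benzyl-(−)-epicatechin, (2R,3R) | C1c2c(OCc3ccccc3)cc(OCc3ccccc3)cc2O[C@H](c2ccc(OCc3ccccc3)c(OCc3ccccc3)c2)[C@@H]1O | intermediate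
19 | 5,7,3',4'-tetra-O-benzyl-8-bromo-(−)-epicatechin, (2R,3R) | C1c2c(OCc3ccccc3)cc(OCc3ccccc3)c(Br)c2O[C@H](c2ccc(OCc3ccccc3)c(OCc3ccccc3)c2)[C@@H]1O | intermediate
20 | (2R,3R,4S)-5,7-bis(benzyloxy)-2-[3,4-bis(benzyloxy)phenyl]-8-bromo-4-(2-hydroxyethoxy)chroman-3-ol (4β ether, 3,4-trans) | OCCO[C@H]1c2c(OCc3ccccc3)cc(OCc3ccccc3)c(Br)c2O[C@H](c2ccc(OCc3ccccc3)c(OCc3ccccc3)c2)[C@@H]1O | intermediate
21 | 5,7,3',4'-tetra-O-benzyl-8-bromoepicatechin-(4β→6)-[5,7-di-O-benzyl-8-bromo-4',5'-O-diphenylmethylene-epigallocatechin 3,3'-bis(3,4,5-tri-O-benzylgallate)]; upper unit (2R,3R) with the C4 aryl trans to the C3 hydroxyl, lower unit (2R,3R) | O=C(Oc1cc([C@H]2Oc3c(Br)c(OCc4ccccc4)c([C@H]4c5c(OCc6ccccc6)cc(OCc6ccccc6)c(Br)c5O[C@H](c5ccc(OCc6ccccc6)c(OCc6ccccc6)c5)[C@@H]4O)c(OCc4ccccc4)c3C[C@H]2OC(=O)c2cc(OCc3ccccc3)c(OCc3ccccc3)c(OCc3ccccc3)c2)cc2OC(c3ccccc3)(c3ccccc3)Oc12)c1cc(OCc2ccccc2)c(OCc2ccccc2)c(OCc2ccccc2)c1 | intermediate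
22 | epicatechin-(4β→6)-epigallocatechin 3,3'-di-O-gallate; upper unit (2R,3R,4S), lower unit (2R,3R) | O=C(Oc1cc([C@H]2Oc3cc(O)c([C@H]4c5c(O)cc(O)cc5O[C@H](c5ccc(O)c(O)c5)[C@@H]4O)c(O)c3C[C@H]2OC(=O)c2cc(O)c(O)c(O)c2)cc(O)c1O)c1cc(O)c(O)c(O)c1 | target

**Step count and risks**

Total step count: 15. Longest linear sequence: 11 steps (steps 2, 3, 4, 5, 6, 7, 8, 9, 10, 14, 15).

Steps most likely to fail:

Step 5. The aldol closure onto the hindered, electron-rich formyl group of 2 may be slow, so that the reversible oxa-Michael adduct reverts or loses enantiomeric purity before ring C is closed. The fallback closes the same C3–C4 linkage by olefin metathesis; it sets out from 2 and 6 and comes back at 11. Wittig methylenation of 2 (Ph3P=CH2, THF) should give 3,5-bis(benzyloxy)-2-vinylphenol F1. Reduction of 6 (NaBH4, CeCl3·7H2O, MeOH) should give the (E)-cinnamyl alcohol F2, which methyl chloroformate and pyridine convert into the methyl carbonate F3. Branched-selective asymmetric allylic etherification of F1 with F3 ([Ir(cod)Cl]2, chiral binaphthol-derived phosphoramidite ligand, Cs2CO3, THF) should give the (S)-aryl allyl ether F4 with the C2 configuration in place. Ring-closing metathesis (second-generation Grubbs catalyst, CH2Cl2, 40 °C) should give the (S)-flav-3-ene F5. Hydroboration–oxidation (BH3·THF; then NaOH, H2O2) should give the 2,3-trans alcohol F6, and Dess–Martin oxidation of F6 gives 11.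

Step 6. The electron-rich enol formate may be epoxidised by the peracid, and the ketone may epimerise at C2 through enolisation while the formate is cleaved. The fallback exchanges the formyl carbon for a C3 heteroatom by a Curtius sequence; it sets out from 9 and comes back at 11. Pinnick oxidation (NaClO2, NaH2PO4, 2-methyl-2-butene, t-BuOH/H2O) should give the carboxylic acid F7. Diphenylphosphoryl azide and Et3N should give the acyl azide F8, which on warming in toluene rearranges to the vinyl isocyanate F9. Hydrolysis of F9 with dilute aqueous HCl in THF gives the enamine and then 11.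

Step 14. Self-condensation of the electrophile at its own free C6 may outrun attack by the hindered C6 of 16, and the Lewis acid may open the ketal on prolonged exposure. The fallback caps both nucleophilic ring A carbons of the electrophile, so that it can be used in excess without oligomerising; it sets out from 18 (with 16) and comes back at 22. Bromination of 18 with NBS (2.2 equiv, CH2Cl2) should give 5,7,3',4'-tetra-O-benzyl-6,8-dibromoepicatechin F10. DDQ and ethylene glycol should give its 4β-(2-hydroxyethoxy) ether F11. Coupling of F11 (excess) with 16 under Me3SiOTf should give the tribromo protected dimer F12, and hydrogenolysis as in step 15 (H2, Pd(OH)2/C, NaOAc) removes all three bromines with the other protecting groups to give 22.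

**Further compounds**

F1 | step 5 | 3,5-bis(benzyloxy)-2-vinylphenol | C=Cc1c(O)cc(OCc2ccccc2)cc1OCc1ccccc1
F2 | step 5 | (E)-3-[2,2-diphenyl-7-(triisopropylsilyloxy)-1,3-benzodioxol-5-yl]prop-2-en-1-ol | OC/C=C/c1cc(O[Si](C(C)C)(C(C)C)C(C)C)c2OC(c3ccccc3)(c3ccccc3)Oc2c1
F3 | step 5 | (E)-3-[2,2-diphenyl-7-(triisopropylsilyloxy)-1,3-benzodioxol-5-yl]prop-2-enyl methyl carbonate | COC(=O)OC/C=C/c1cc(O[Si](C(C)C)(C(C)C)C(C)C)c2OC(c3ccccc3)(c3ccccc3)Oc2c1
F4 | step 5 | (S)-1-[2,2-diphenyl-7-(triisopropylsilyloxy)-1,3-benzodioxol-5-yl]prop-2-enyl 3,5-bis(benzyloxy)-2-vinylphenyl ether | C=Cc1c(OCc2ccccc2)cc(OCc2ccccc2)cc1O[C@@H](C=C)c1cc(O[Si](C(C)C)(C(C)C)C(C)C)c2OC(c3ccccc3)(c3ccccc3)Oc2c1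
F5 | step 5 | (S)-5,7-bis(benzyloxy)-2-[2,2-diphenyl-7-(triisopropylsilyloxy)-1,3-benzodioxol-5-yl]-2H-chromene | CC(C)[Si](Oc1cc([C@H]2Oc3cc(OCc4ccccc4)cc(OCc4ccccc4)c3C=C2)cc2OC(c3ccccc3)(c3ccccc3)Oc12)(C(C)C)C(C)C
F6 | step 5 | (2R,3S)-5,7-bis(benzyloxy)-2-[2,2-diphenyl-7-(triisopropylsilyloxy)-1,3-benzodioxol-5-yl]chroman-3-ol | CC(C)[Si](Oc1cc([C@H]2Oc3cc(OCc4ccccc4)cc(OCc4ccccc4)c3C[C@@H]2O)cc2OC(c3ccccc3)(c3ccccc3)Oc12)(C(C)C)C(C)C
F7 | step 6 | (R)-5,7-bis(benzyloxy)-2-[2,2-diphenyl-7-(triisopropylsilyloxy)-1,3-benzodioxol-5-yl]-2H-chromene-3-carboxylic acid | CC(C)[Si](Oc1cc([C@H]2Oc3cc(OCc4ccccc4)cc(OCc4ccccc4)c3C=C2C(=O)O)cc2OC(c3ccccc3)(c3ccccc3)Oc12)(C(C)C)C(C)C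
F8 | step 6 | (R)-5,7-bis(benzyloxy)-2-[2,2-diphenyl-7-(triisopropylsilyloxy)-1,3-benzodioxol-5-yl]-2H-chromene-3-carbonyl azide | CC(C)[Si](Oc1cc([C@H]2Oc3cc(OCc4ccccc4)cc(OCc4ccccc4)c3C=C2C(=O)N=[N+]=[N-])cc2OC(c3ccccc3)(c3ccccc3)Oc12)(C(C)C)C(C)C
F9 | step 6 | (R)-5,7-bis(benzyloxy)-2-[2,2-diphenyl-7-(triisopropylsilyloxy)-1,3-benzodioxol-5-yl]-3-isocyanato-2H-chromene | CC(C)[Si](Oc1cc([C@H]2Oc3cc(OCc4ccccc4)cc(OCc4ccccc4)c3C=C2N=C=O)cc2OC(c3ccccc3)(c3ccccc3)Oc12)(C(C)C)C(C)C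
F10 | step 14 | 5,7,3',4'-tetra-O-benzyl-6,8-dibromo-(−)-epicatechin, (2R,3R) | C1c2c(OCc3ccccc3)c(Br)c(OCc3ccccc3)c(Br)c2O[C@H](c2ccc(OCc3ccccc3)c(OCc3ccccc3)c2)[C@@H]1O
F11 | step 14 | 5,7,3',4'-tetra-O-benzyl-6,8-dibromo-4β-(2-hydroxyethoxy)epicatechin (3,4-trans) | OCCO[C@H]1c2c(OCc3ccccc3)c(Br)c(OCc3ccccc3)c(Br)c2O[C@H](c2ccc(OCc3ccccc3)c(OCc3ccccc3)c2)[C@@H]1O
F12 | step 14 | 5,7,3',4'-tetra-O-benzyl-6,8-dibromoepicatechin-(4β→6)-[5,7-di-O-benzyl-8-bromo-4',5'-O-diphenylmethylene-epigallocatechin 3,3'-bis(3,4,5-tri-O-benzylgallate)] | O=C(Oc1cc([C@H]2Oc3c(Br)c(OCc4ccccc4)c([C@H]4c5c(OCc6ccccc6)c(Br)c(OCc6ccccc6)c(Br)c5O[C@H](c5ccc(OCc6ccccc6)c(OCc6ccccc6)c5)[C@@H]4O)c(OCc4ccccc4)c3C[C@H]2OC(=O)c2cc(OCc3ccccc3)c(OCc3ccccc3)c(OCc3ccccc3)c2)cc2OC(c3ccccc3)(c3ccccc3)Oc12)c1cc(OCc2ccccc2)c(OCc2ccccc2)c(OCc2ccccc2)c1
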